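**Strategy.** The eleven-membered carbocycle is opened at the bond between the carbinol carbon C1 and the methyl-bearing alkenyl carbon C2. The key step exploits the allylic alcohol unit C1(O)–C2(CH3)=C3 of the cycloundecadiene ring. A ligand-controlled intramolecular Nozaki–Hiyama–Kishi coupling of a (Z)-alkenyl iodide with an aldehyde closes the ring, forms C1–C2, sets the C1 stereocentre and carries the Z geometry of C2=C3 into the ring in one operation. Its precursor is the acyclic (3E,10Z)-11-iodo-4,8,8-trimethyldodeca-3,10-dienal, built by B-alkyl Suzuki coupling and iodo-Wittig olefination. Esterification with acetyl-protected vanillic acid and phenol release finish the route.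

Key step: step 10

Remark (assumption on the chemistry): the sense of induction of the oxazoline sulfonamide ligand in a ring-closing Ni/Cr coupling is assumed, not established. The (S)-ligand is written as the antipode that should give Si-face addition (1R); its mirror image would be used if the opposite sense were found. Compounds 1, 4 and 15 are taken as commercially available. Ring atoms are numbered as in the name of 14 (C1 carbinol carbon, C2=C3 the Z alkene, C5 the gem-dimethyl carbon, C9=C10 the E alkene).

**Step 1**
Reactants: 1 diethyl 2-(propan-2-ylidene)malonate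
Product: 2 diethyl 2-(2-methylpent-4-en-2-yl)malonate
Conditions: allylMgBr (1.3 equiv), CuI (5 mol %), THF, −30 to 0 °C; aq. NH4Cl
Reagents that add atoms: allylmagnesium bromide, C=CC[Mg]Br
Why: Copper-catalysed conjugate addition of the allyl Grignard reagent to the doubly activated alkylidene malonate should build the gem-dimethyl quaternary carbon, the malonate acceptor suppressing 1,2-addition.

**Step 2**
Reactants: 2 diethyl 2-(2-methylpent-4-en-2-yl)malonate
Product: 3 ethyl 3,3-dimethylhex-5-enoate
Conditions: LiCl (2 equiv), H2O (2 equiv), DMSO, 160 °C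
Reagents that add atoms: none
Why: Krapcho dealkoxycarbonylation, in which chloride dealkylates one ester and the resulting carboxylate loses CO2, should leave the mono-ester and not touch the terminal alkene.

**Step 3**
Reactants: 4 pent-3-yn-1-ol
Product: 5 tert-butyldimethyl(pent-3-yn-1-yloxy)silane
Conditions: TBSCl, imidazole, CH2Cl2, 0 °C to rt
Reagents that add atoms: tert-butyldimethylsilyl chloride, CC(C)(C)[Si](C)(C)Cl
Why: Standard silylation of a primary alcohol masks the hydroxyl through the organometallic steps that follow.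

**Step 4**
Reactants: 5 tert-butyldimethyl(pent-3-yn-1-yloxy)silane
Product: 7 tert-butyl{[(3E)-4-iodopent-3-en-1-yl]oxy}dimethylsilane, via alkenylzirconocene chloride 6 (not isolated)
Conditions: Cp2Zr(H)Cl (2.2 equiv), THF, 50 °C; then I2, 0 °C
Reagents that add atoms: iodine, II
Why: Hydrozirconation is a syn addition that, with excess reagent and warming, should equilibrate zirconium to the less hindered methyl-bearing alkyne carbon, and iodinolysis with retention should then give the (E)-2-iodoalk-2-ene.

**Step 5**
Reactants: 3 ethyl 3,3-dimethylhex-5-enoate; 7 tert-butyl{[(3E)-4-iodopent-3-en-1-yl]oxy}dimethylsilane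
Product: 9 ethyl (7E)-10-[(tert-butyldimethylsilyl)oxy]-3,3,7-trimethyldec-7-enoate, via B-alkyl-9-BBN borane 8 (not isolated)
Conditions: 3, 9-BBN-H, THF, 0 °C to rt; then 7, Pd(dppf)Cl2 (5 mol %), AsPh3, Cs2CO3, DMF/THF/H2O, rt
Reagents that add atoms: none
Why: 9-BBN should hydroborate the terminal alkene anti-Markovnikov without touching the ester, and the B-alkyl Suzuki–Miyaura coupling should join the sp3 carbon to the alkenyl iodide with retention of the E geometry.

**Step 6**
Reactants: 9 ethyl (7E)-10-[(tert-butyldimethylsilyl)oxy]-3,3,7-trimethyldec-7-enoate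
Product: 10 (7E)-10-[(tert-butyldimethylsilyl)oxy]-3,3,7-trimethyldec-7-enal
Conditions: i-Bu2AlH (1.1 equiv), CH2Cl2, −78 °C; MeOH, then aq. Rochelle salt
Reagents that add atoms: none
Why: Partial ester reduction should stop at the aldehyde because the tetrahedral aluminium hemiacetal is stable at −78 °C and collapses only on work-up.

**Step 7**
Reactants: 10 (7E)-10-[(tert-butyldimethylsilyl)oxy]-3,3,7-trimethyldec-7-enal
Product: 11 tert-butyl{[(3E,10Z)-11-iodo-4,8,8-trimethyldodeca-3,10-dien-1-yl]oxy}dimethylsilane
Conditions: EtPPh3I, n-BuLi, THF, rt; I2, −78 °C; NaN(SiMe3)2, −20 °C; then 10, −78 °C to rt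
Reagents that add atoms: ethyltriphenylphosphonium iodide, CC[P+](c1ccccc1)(c1ccccc1)c1ccccc1.[I-]; iodine, II
Why: Stork–Zhao-type Wittig olefination with the α-iodo ylide Ph3P=C(I)CH3 is kinetically Z-selective and should place iodine cis to the chain, which is the geometry the ring alkene C2=C3 needs.

**Step 8**
Reactants: 11 tert-butyl{[(3E,10Z)-11-iodo-4,8,8-trimethyldodeca-3,10-dien-1-yl]oxy}dimethylsilane
Product: 12 (3E,10Z)-11-iodo-4,8,8-trimethyldodeca-3,10-dien-1-ol
Conditions: camphorsulfonic acid (10 mol %), MeOH/CH2Cl2, 0 °C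
Reagents that add atoms: none
Why: Acid-catalysed methanolysis should remove the primary TBS ether without base, so the (Z)-alkenyl iodide is not exposed to dehydrohalogenation.

**Step 9**
Reactants: 12 (3E,10Z)-11-iodo-4,8,8-trimethyldodeca-3,10-dien-1-ol
Product: 13 (3E,10Z)-11-iodo-4,8,8-trimethyldodeca-3,10-dienal
Conditions: Dess–Martin periodinane, NaHCO3, CH2Cl2, 0 °C to rt; crude aldehyde used at once
Reagents that add atoms: none
Why: Buffered Dess–Martin oxidation should give the β,γ-unsaturated aldehyde under near-neutral conditions, which limits migration of its C3=C4 double bond into conjugation.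

**Step 10**
Reactants: 13 (3E,10Z)-11-iodo-4,8,8-trimethyldodeca-3,10-dienal
Product: 14 (1R,2Z,9E)-2,5,5,9-tetramethylcycloundeca-2,9-dien-1-ol
Conditions: CrCl2 (4 equiv), N-{2-[(4S)-4-isopropyl-4,5-dihydrooxazol-2-yl]-6-methylphenyl}methanesulfonamide (4.4 equiv), Et3N (4.4 equiv), THF, rt; NiCl2 (0.2 equiv); then 13 by syringe pump over 10 h to 2 mM, rt; aq. ethylenediamine
Reagents that add atoms: none
Why: Zerovalent nickel, formed from NiCl2 and CrCl2, should insert into the C–I bond with retention, and transmetalation should give an alkenyl species of trivalent chromium carrying the chiral ligand, which adds to the aldehyde through a closed chromium-bound transition state (Nozaki–Hiyama–Kishi reaction). The closest known reaction type is the ligand-controlled asymmetric Ni/Cr coupling of alkenyl iodides with aliphatic aldehydes and its use in macrocyclisation. The eleven-membered carbocycle should close in the 11-exo-trig mode, by attack of C11 of 13 (ring C2) on the carbonyl carbon C1. The new stereocentre C1 is controlled only by the sulfonamide ligand on chromium (reagent control, Si-face attack giving 1R), since the substrate has no other stereocentre. The step needs chemoselective activation of the C–I bond beside an enolisable aldehyde, which the low basicity and carbonyl selectivity of organochromium reagents secure. It also needs ring closure over oligomerisation, which high dilution, the Z geometry of C10=C11 in 13 (turning the chain back toward the aldehyde) and the gem-dimethyl group should secure, and retention of both alkene geometries, which the configurational stability of alkenylchromium species and the non-basic medium should secure.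

**Step 11**
Reactants: 14 (1R,2Z,9E)-2,5,5,9-tetramethylcycloundeca-2,9-dien-1-ol; 15 4-acetoxy-3-methoxybenzoic acid
Product: 16 (1R,2Z,9E)-2,5,5,9-tetramethylcycloundeca-2,9-dien-1-yl 4-acetoxy-3-methoxybenzoate
Conditions: DCC, DMAP (10 mol %), CH2Cl2, 0 °C to rt
Reagents that add atoms: none
Why: Steglich esterification acylates the secondary allylic alcohol on oxygen, so C1 keeps its configuration, and the acetate on the phenol prevents self-acylation of the acid.

**Step 12**
Reactants: 16 (1R,2Z,9E)-2,5,5,9-tetramethylcycloundeca-2,9-dien-1-yl 4-acetoxy-3-methoxybenzoate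
Product: 17 (1R,2Z,9E)-2,5,5,9-tetramethylcycloundeca-2,9-dien-1-yl 4-hydroxy-3-methoxybenzoate
Conditions: pyrrolidine (3 equiv), CH2Cl2, 0 °C
Reagents that add atoms: none
Why: Aminolysis should cleave the activated aryl acetate much faster than the hindered secondary alkyl benzoate, freeing the phenol without touching C1 or the alkenes.

**Compound list**
1 | diethyl 2-(propan-2-ylidene)malonate | CC(C)=C(C(=O)OCC)C(=O)OCC | starting material
2 | diethyl 2-(2-methylpent-4-en-2-yl)malonate | C=CCC(C)(C)C(C(=O)OCC)C(=O)OCC | intermediate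
3 | ethyl 3,3-dimethylhex-5-enoate | C=CCC(C)(C)CC(=O)OCC | intermediate
4 | pent-3-yn-1-ol | CC#CCCO | starting material
5 | tert-butyldimethyl(pent-3-yn-1-yloxy)silane | CC#CCCO[Si](C)(C)C(C)(C)C | intermediate
6 | chlorobis(cyclopentadienyl){(2E)-5-[(tert-butyldimethylsilyl)oxy]pent-2-en-2-yl}zirconium (alkenylzirconocene chloride, not isolated) | C/C(=C\CCO[Si](C)(C)C(C)(C)C)[Zr](Cl)(C1C=CC=C1)C1C=CC=C1 | intermediate
7 | tert-butyl{[(3E)-4-iodopent-3-en-1-yl]oxy}dimethylsilane | C/C(I)=C\CCO[Si](C)(C)C(C)(C)C | intermediate
8 | ethyl 6-(9-borabicyclo[3.3.1]nonan-9-yl)-3,3-dimethylhexanoate (not isolated) | CCOC(=O)CC(C)(C)CCCB1C2CCCC1CCC2 | intermediate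
9 | ethyl (7E)-10-[(tert-butyldimethylsilyl)oxy]-3,3,7-trimethyldec-7-enoate | CCOC(=O)CC(C)(C)CCC/C(C)=C/CCO[Si](C)(C)C(C)(C)C | intermediate
10 | (7E)-10-[(tert-butyldimethylsilyl)oxy]-3,3,7-trimethyldec-7-enal | O=CCC(C)(C)CCC/C(C)=C/CCO[Si](C)(C)C(C)(C)C | intermediate
11 | tert-butyl{[(3E,10Z)-11-iodo-4,8,8-trimethyldodeca-3,10-dien-1-yl]oxy}dimethylsilane | C/C(I)=C/CC(C)(C)CCC/C(C)=C/CCO[Si](C)(C)C(C)(C)C | intermediate
12 | (3E,10Z)-11-iodo-4,8,8-trimethyldodeca-3,10-dien-1-ol | C/C(I)=C/CC(C)(C)CCC/C(C)=C/CCO | intermediate
13 | (3E,10Z)-11-iodo-4,8,8-trimethyldodeca-3,10-dienal | C/C(I)=C/CC(C)(C)CCC/C(C)=C/CC=O | intermediate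
14 | (1R,2Z,9E)-2,5,5,9-tetramethylcycloundeca-2,9-dien-1-ol | O[C@@H]1C/C=C(\C)CCCC(C)(C)C/C=C\1C | intermediate
15 | 4-acetoxy-3-methoxybenzoic acid | COc1cc(C(=O)O)ccc1OC(C)=O | starting material
16 | (1R,2Z,9E)-2,5,5,9-tetramethylcycloundeca-2,9-dien-1-yl 4-acetoxy-3-methoxybenzoate | COc1cc(C(=O)O[C@@H]2C/C=C(\C)CCCC(C)(C)C/C=C\2C)ccc1OC(C)=O | intermediate
17 | (1R,2Z,9E)-2,5,5,9-tetramethylcycloundeca-2,9-dien-1-yl 4-hydroxy-3-methoxybenzoate | COc1cc(C(=O)O[C@@H]2C/C=C(\C)CCCC(C)(C)C/C=C\2C)ccc1O | target

**Totals.** Total step count: 12. Longest linear sequence: 10 steps (steps 1, 2, 5, 6, 7, 8, 9, 10, 11, 12); steps 3 and 4 form the side branch to 7.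

**Steps most likely to fail**

1. Step 10. The facial selectivity of the carbonyl addition may be low or reversed in a ring-closing transition state, intermolecular coupling may compete, and the C3=C4 double bond of the aldehyde may move into conjugation before closure. The fallback separates ring closure from stereocontrol and sets out from 13. An achiral Ni/Cr coupling (CrCl2, NiCl2 cat., DMSO, rt, high dilution) should still form the same bond and ring, giving racemic (2Z,9E)-2,5,5,9-tetramethylcycloundeca-2,9-dien-1-ol F1. Buffered Dess–Martin oxidation should give (2Z,9E)-2,5,5,9-tetramethylcycloundeca-2,9-dien-1-one F2. Corey–Bakshi–Shibata reduction with the (S)-methyl oxazaborolidine and catecholborane (toluene, −78 °C) treats the α-methyl alkenyl arm as the large group and should deliver the 1R alcohol, returning to the route at 14.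

2. Step 7. The α-iodo ylide may lose iodine or react sluggishly with the β-quaternary aldehyde, and Z selectivity may erode. The fallback builds the haloalkene stepwise by cross-coupling and sets out from 10. Corey–Fuchs dibromo-olefination (CBr4, PPh3, CH2Cl2, 0 °C) should give tert-butyl{[(3E)-11,11-dibromo-4,8,8-trimethylundeca-3,10-dien-1-yl]oxy}dimethylsilane F3. Trans-selective Negishi monomethylation (Me2Zn, Pd(DPEphos)Cl2 cat., THF) replaces the bromine trans to the chain and should give tert-butyl{[(3E,10Z)-11-bromo-4,8,8-trimethyldodeca-3,10-dien-1-yl]oxy}dimethylsilane F4. Copper-catalysed halogen exchange (CuI cat., trans-N,N'-dimethylcyclohexane-1,2-diamine, NaI, dioxane, 110 °C) with retention should return to the route at 11.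

3. Step 6. The aluminium hemiacetal may collapse before the quench, so reduction runs past the aldehyde. The fallback replaces partial reduction by a reduce-then-oxidise sequence and sets out from 9. LiAlH4 (THF, 0 °C) should give (7E)-10-[(tert-butyldimethylsilyl)oxy]-3,3,7-trimethyldec-7-en-1-ol F5, and buffered Dess–Martin oxidation should return to the route at 10.

**Further compounds**
F1 | step 10 | racemic (2Z,9E)-2,5,5,9-tetramethylcycloundeca-2,9-dien-1-ol | OC1C/C=C(\C)CCCC(C)(C)C/C=C\1C
F2 | step 10 | (2Z,9E)-2,5,5,9-tetramethylcycloundeca-2,9-dien-1-one | O=C1C/C=C(\C)CCCC(C)(C)C/C=C\1C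
F3 | step 7 | tert-butyl{[(3E)-11,11-dibromo-4,8,8-trimethylundeca-3,10-dien-1-yl]oxy}dimethylsilane | BrC(Br)=CCC(C)(C)CCC/C(C)=C/CCO[Si](C)(C)C(C)(C)C
F4 | step 7 | tert-butyl{[(3E,10Z)-11-bromo-4,8,8-trimethyldodeca-3,10-dien-1-yl]oxy}dimethylsilane | C/C(Br)=C/CC(C)(C)CCC/C(C)=C/CCO[Si](C)(C)C(C)(C)C
F5 | step 6 | (7E)-10-[(tert-butyldimethylsilyl)oxy]-3,3,7-trimethyldec-7-en-1-ol | OCCC(C)(C)CCC/C(C)=C/CCO[Si](C)(C)C(C)(C)C
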